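## The problem

The target consists of two benzophenones joined by one methylene carbon. The bridge links C3 of the 2,6-dihydroxy-4-methoxyphenyl (phloroglucinol) ring of one half to the same position of the other half. The halves differ at one oxygen only: the 6-methyl (orcinol) ring is 2,4-dihydroxylated in the dihydroxy half and 2-methoxy-4-hydroxy in the methoxy half. Of ten phenolic oxygens, three must end as methyl ethers and seven as free hydroxyls, and the single difference has to be fixed before the halves meet. Each ketone carbon lies between four ortho substituents, so acylation of either ring carbon, or aryl-metal addition from it, is the least reliable bond to make. There is no stereocentre and the twisted diaryl ketones are not configurationally stable, so nothing has to be controlled and nothing can direct. The free polyphenol is easily oxidised, 2-hydroxy-2'-alkoxybenzophenones close to xanthones under strong base or hot acid, and the bridge of a bis-phloroglucinol exchanges partners in alkali. A formaldehyde condensation of two different monomers would also give both symmetrical dimers, so the bridge must be made late, directionally and mildly. The opening is the contiguous array on each orcinol ring of the ketone-bearing C1, the methyl-bearing C6 and the oxygen-bearing C2. This is the pattern of C5, C6 and C4 of a 5-aroyl-4-alkoxy-6-methyl-2-pyrone, whose C3 becomes the ring CH, leaving only C4–O and C5–H to come from a two-carbon ynol ether with CO2 as the sole by-product.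

## Retrosynthesis

**25 from 24.** The last operation should only unmask phenols. The target 25 is traced to its bis-silyl ether 24, in which the 4-oxygen of each orcinol ring carries the triisopropylsilyl (TIPS) group that the key step installs. No skeletal bond is cut. The gain is that during bridge formation the orcinol rings cannot act as phenoxide nucleophiles para to their open positions. The forward step must cleave two aryl silyl ethers without a base strong enough to exchange the bridge or close a xanthone.

**24 from 21 and 19.** The bond from the bridge carbon to C3 of the dihydroxy-half phloroglucinol ring is cut. The electrophile is the ortho-quinone methide 23, set free from the Mannich salt 21 through its free base 22. The nucleophile is the dihydroxy-half monomer 19. This polarity is preferred over the reverse, and over a symmetrical one-carbon electrophile acting on both monomers, for two reasons. The precursor of 21 has no free hydroxyl on its orcinol ring, so the aminomethyl group can only enter the phloroglucinol ring. In both 21 and 19 the two open phloroglucinol positions are equivalent by symmetry, so one constitution results. The dimer is reduced to two monomeric benzophenones. The forward reaction needs the quinone methide to form under mild, weakly basic conditions and to meet 19 in excess.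

**21 from 15 and 20.** The benzylic C–N bond and the ring C–CH2 bond go back to the methoxy-half monomer 15 and the iminium salt 20. An ortho-hydroxybenzylamine is the most easily stored quinone methide precursor, and keeping it as the hydroiodide stops it from ionising before the partner is present.

**15 from 14, and 19 from 18.** Only O–benzyl bonds are cut. Every oxygen that ends as a free hydroxyl and does not come from the alkyne is carried as a benzyl ether, every final methyl ether is a methyl ether from the start, and the remaining oxygen is silylated. An all-methyl series would be simpler to carry. The methoxy half would then require two ortho methyl ethers on one ring to fall while a third, equally ortho to the ketone, stays, and no Lewis acid makes that distinction. Hydrogenolysis does.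

**14 from 8 and 12, and 18 from 16 and 12 (key cut).** In the orcinol ring, the bond from the methyl-bearing carbon to the neighbouring CH and the bond from the silyloxy carbon to the CH on its other side are cut. This returns the 5-aroyl-2-pyrones 8 and 16 and the siloxyalkyne 12. Cutting at the ketone (acylation of an orcinol or a phloroglucinol) would simplify more, but it puts the bond formation at a di-ortho-substituted carbon. Here the ketone exists before the ring does. The forward step needs one orientation of the alkyne on the pyrone and clean extrusion of the lactone bridge.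

**8 and 16 from 7.** The two pyrones differ only in the O-alkyl group at C4 and come from the single 4-hydroxypyrone 7 by O-methylation or O-benzylation. This is the only point at which the two halves diverge, and it decides which half each sample becomes.

**7 from 4 and 5; 4 from 2 and 3; 2 from 1.** The pyrone C2–C3–C4 unit is cut away as malonyl dichloride 5, leaving the 1,3-diketone 4. A Claisen cut gives the aryl methyl ketone 2 and ethyl acetate 3, and 2 is the dibenzyl ether of the purchasable acetophenone 1. The hindered ketone is thus bought, not made. The forward annulation must close the lactone through the acetyl oxygen, not the aroyl oxygen.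

**12 from 9.** The C–O bond of the ynol ether is cut, leading to acetylene 9 through its lithium salt 10 and the ynolate 11.

## Roads not taken

**Alternative 1:** The methoxy-half orcinol ring could be cut between the ketone-bearing and the methoxy-bearing carbons and between the methyl-bearing carbon and its neighbouring CH. In the forward direction the ynone A2 would take up the ketene-acetal diene A3 in a normal-demand Diels–Alder reaction. Loss of one alkoxy group aromatises the adduct, and hydrolysis of the silyl enol ether leaves the phenol A1.
- Merits: the diene is strongly polarised and its orientation with acyl alkynes is dependable, no gas is lost, the temperature is lower, and A1 already has its 2-methoxy and 4-hydroxy groups differentiated.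
- Concession: for the methoxy half alone this road is shorter than the pyrone road.
- Weak points: A2 is an internal alkyne with a methyl group on its β-carbon and a carbonyl twisted by the di-ortho-substituted aryl group, a sluggish partner for a hydrolytically fragile diene. The acetal terminus can only deliver a methyl ether, so the dihydroxy half would need a second, less accessible diene. The 4-hydroxyl emerges free and must be protected in an extra step before the bridge is made.
- What the chosen plan offers instead: one hydroxypyrone 7 serving both halves by choice of the O-alkyl group, one dienophile 12 for both, and a silyl ether that arrives with the ring.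

**Alternative 2:** Both phloroglucinol rings could be cut at the bond between the ketone-bearing carbon and one hydroxyl-bearing carbon, with the bridge already in place. In the forward direction the methylene-bridged bis-pyrone A5 would be opened at both lactones by a chelating magnesium alkoxide. Each aroylmethyl carbon would then attack the former lactone carbonyl in a Claisen closure to give the tri-O-benzyl target A4.
- Merits: the route is biomimetic and convergent, two rings form in one operation, the methoxy/hydroxy pattern of both phloroglucinol rings comes out unaided, and the bridge is set where C3 is the only nucleophilic carbon.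
- Concession: in convergence and in ring-site selectivity this road is better than the chosen one.
- Weak points: the unsymmetrical bridge problem is only moved back to the pyrone stage, where two different pyrones must still be joined by one carbon. Each aroylmethyl side chain requires acylating a pyrone methyl anion with a di-ortho-substituted benzoate, so the hindered ketone is formed by attack on a hindered ester. The recyclisation must succeed twice on a late, C3-substituted substrate, and a half-reacted or aldol-closed product would be hard to separate.
- What the chosen plan offers instead: each ring-forming step is run on a monomer, the hindered ketone comes from an unhindered methyl ketone enolate, and a failed cycloaddition costs one half, not the dimer.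

**Alternative 3:** The phloroglucinol ring of the methoxy half could be grown onto the bridge carbon. The cyclobutenone A7, which carries the protected dihydroxy-half benzophenone on its C4 methylene, would be heated with 12. Electrocyclic opening to a vinylketene, [2+2] addition of the alkyne, a second opening and a six-electron closure would give the phenol A6.
- Merits: the bridge is unambiguous, with no quinone methide, no homo-dimer and no exchange.
- Concession: in the certainty of the bridge this road is better than the chosen one.
- Weak points: it builds one ring of four. A6 still lacks the methoxy-half aroyl group, which would have to be introduced by acylating a ring carbon flanked by two oxygens with a di-ortho-substituted acyl donor, in competition with the other open ring carbon. That is the bond the chosen plan avoids. A7 needs its own multistep preparation from a dihydroxy-half monomer that has to be made anyway.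
- What the chosen plan offers instead: a directed Mannich and quinone methide coupling, made selective by the symmetry of both nucleophilic rings and by the silyl groups, with both ketones in place before the halves meet.

Key step: step 6

Assumption: compounds 1, 3, 5, 9 and 20 are taken as purchasable. The target is achiral, and the transient bicyclic lactones 13 and 17 are racemic.

## Route

Step 1
Reactants: 1 1-(2,6-dihydroxy-4-methoxyphenyl)ethan-1-one
Product: 2 1-[2,6-bis(benzyloxy)-4-methoxyphenyl]ethan-1-one
Conditions: BnBr, K2CO3, DMF, 70 °C
Reagents that add atoms: benzyl bromide, BrCc1ccccc1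
Why: Williamson ether synthesis; both phenols are hydrogen-bonded to the ketone, so DMF and heat are used, and the benzyl ethers then survive every step up to hydrogenolysis.

Step 2
Reactants: 2 1-[2,6-bis(benzyloxy)-4-methoxyphenyl]ethan-1-one; 3 ethyl acetate
Product: 4 1-[2,6-bis(benzyloxy)-4-methoxyphenyl]butane-1,3-dione
Conditions: NaH, EtOAc, THF, reflux; then aq. HCl
Reagents that add atoms: none
Why: Crossed Claisen condensation of the methyl ketone enolate with the ester; the diketone is removed from the equilibrium as its sodium enolate, and the hindered aryl ketone cannot self-condense.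

Step 3
Reactants: 4 1-[2,6-bis(benzyloxy)-4-methoxyphenyl]butane-1,3-dione; 5 malonyl dichloride
Product: 7 5-[2,6-bis(benzyloxy)-4-methoxybenzoyl]-4-hydroxy-6-methyl-2H-pyran-2-one, via C-acylated triketo acid chloride 6 (not isolated)
Conditions: CH2Cl2, 0 °C to 40 °C, no base
Reagents that add atoms: none
Why: Malonyl dichloride annulation of a 1,3-dicarbonyl compound to a 4-hydroxy-2-pyrone: the central enol carbon is acylated to 6 and an enol oxygen closes the lactone on the second acid chloride; closure through the acetyl oxygen is expected because the aroyl oxygen is shielded by two ortho benzyloxy groups.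

Step 4
Reactants: 7 5-[2,6-bis(benzyloxy)-4-methoxybenzoyl]-4-hydroxy-6-methyl-2H-pyran-2-one
Product: 8 5-[2,6-bis(benzyloxy)-4-methoxybenzoyl]-4-methoxy-6-methyl-2H-pyran-2-one
Conditions: Me2SO4, K2CO3, acetone, reflux
Reagents that add atoms: dimethyl sulfate, COS(=O)(=O)OC
Why: O-Alkylation of the vinylogous acid; with dimethyl sulfate and carbonate, 4-hydroxy-2-pyrones give the 4-methoxy-2-pyrone, not the 2-methoxy-4-pyrone, and this methyl group becomes the 2-methoxy group of the methoxy half.

Step 5
Reactants: 9 acetylene
Product: 12 (triisopropylsilyloxy)ethyne, via lithium acetylide 10 (not isolated), via lithium ethynolate 11 (not isolated)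
Conditions: n-BuLi, THF, −78 °C; t-BuOOLi (from t-BuOOH and LiN(SiMe3)2), −78 to 0 °C; i-Pr3SiCl, −78 °C to rt
Reagents that add atoms: tert-butyl hydroperoxide, CC(C)(C)OO; chlorotriisopropylsilane, CC(C)[Si](Cl)(C(C)C)C(C)C
Why: Oxidation of a lithium acetylide by lithium tert-butyl peroxide transfers oxygen to carbon and gives the ynolate, which a bulky chlorosilane silylates on oxygen to the siloxyalkyne.

Step 6
Reactants: 8 5-[2,6-bis(benzyloxy)-4-methoxybenzoyl]-4-methoxy-6-methyl-2H-pyran-2-one; 12 (triisopropylsilyloxy)ethyne
Product: 14 [2,6-bis(benzyloxy)-4-methoxyphenyl][2-methoxy-6-methyl-4-(triisopropylsilyloxy)phenyl]methanone, via bicyclic bridged lactone 13 (not isolated)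
Conditions: 12 (2–3 equiv), toluene, 110 °C, sealed tube
Reagents that add atoms: none
Why: The diene C3=C4–C5=C6 of 8, made electron-poor by the lactone carbonyl and the 5-aroyl group, and the electron-rich alkyne of 12 should combine in an inverse-electron-demand Diels–Alder reaction, the closest known type being the cycloaddition of 5-acyl and 5-alkoxycarbonyl 2-pyrones (coumalates) with ynamines and alkynyl ethers. The alkyne CH, its nucleophilic terminus, bonds to C6, which is the β-carbon of both the aroyl enone and the vinylogous lactone, and the siloxy-bearing carbon bonds to C3, the terminus made nucleophilic by the 4-methoxy group; the addition may be concerted and asynchronous or pass through a zwitterion, with the same outcome. This [4+2] closure gives the bridged lactone 13, which loses its CO2 bridge in a retro-[4+2] step driven by aromatisation, so the carbocycle is closed by cycloaddition and made aromatic by cycloreversion. No stereocentre remains, since the two bridgehead centres of 13 vanish with the CO2. The selectivity needed is the orientation of the alkyne (CH to C6, not to C3); it is secured by the matched polarisation just described and by the unsubstituted alkyne carbon being the one that meets the methyl-bearing C6. The ketone is a spectator, so the tetra-ortho-substituted benzophenone arises without any bond being made to a hindered ring carbon.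

Step 7
Reactants: 14 [2,6-bis(benzyloxy)-4-methoxyphenyl][2-methoxy-6-methyl-4-(triisopropylsilyloxy)phenyl]methanone
Product: 15 (2,6-dihydroxy-4-methoxyphenyl)[2-methoxy-6-methyl-4-(triisopropylsilyloxy)phenyl]methanone
Conditions: H2 (1 atm), 10% Pd/C, EtOAc, rt
Reagents that add atoms: none
Why: Hydrogenolysis of aryl benzyl ethers; the hindered, hydrogen-bonded diaryl ketone, the methyl ethers and the aryl silyl ether should be inert in ethyl acetate.

Step 8
Reactants: 7 5-[2,6-bis(benzyloxy)-4-methoxybenzoyl]-4-hydroxy-6-methyl-2H-pyran-2-one
Product: 16 4-(benzyloxy)-5-[2,6-bis(benzyloxy)-4-methoxybenzoyl]-6-methyl-2H-pyran-2-one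
Conditions: BnOH, PPh3, DIAD, THF, 0 °C to rt
Reagents that add atoms: benzyl alcohol, OCc1ccccc1
Why: Mitsunobu alkylation of the acidic 4-hydroxy-2-pyrone takes place on O4 and avoids the C3-benzylation that benzyl halides and carbonate can give; this benzyl group becomes the free 2-hydroxyl of the dihydroxy half.

Step 9
Reactants: 16 4-(benzyloxy)-5-[2,6-bis(benzyloxy)-4-methoxybenzoyl]-6-methyl-2H-pyran-2-one; 12 (triisopropylsilyloxy)ethyne
Product: 18 [2-(benzyloxy)-6-methyl-4-(triisopropylsilyloxy)phenyl][2,6-bis(benzyloxy)-4-methoxyphenyl]methanone, via bicyclic bridged lactone 17 (not isolated)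
Conditions: 12 (2–3 equiv), toluene, 110 °C, sealed tube
Reagents that add atoms: none
Why: The same inverse-electron-demand Diels–Alder reaction and CO2 extrusion as in step 6; the 4-benzyloxy group polarises the diene as the 4-methoxy group does, so the same orientation is expected.

Step 10
Reactants: 18 [2-(benzyloxy)-6-methyl-4-(triisopropylsilyloxy)phenyl][2,6-bis(benzyloxy)-4-methoxyphenyl]methanone
Product: 19 (2,6-dihydroxy-4-methoxyphenyl)[2-hydroxy-6-methyl-4-(triisopropylsilyloxy)phenyl]methanone
Conditions: H2 (1 atm), 10% Pd/C, EtOAc, rt
Reagents that add atoms: none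
Why: Hydrogenolysis of three aryl benzyl ethers under the conditions of step 7 leaves the 4-methoxy group and the silyl ether, which gives the dihydroxy-half monomer with only its orcinol 4-oxygen masked.

Step 11
Reactants: 15 (2,6-dihydroxy-4-methoxyphenyl)[2-methoxy-6-methyl-4-(triisopropylsilyloxy)phenyl]methanone; 20 N,N-dimethylmethyleneiminium iodide
Product: 21 {2,4-dihydroxy-6-methoxy-3-[2-methoxy-6-methyl-4-(triisopropylsilyloxy)benzoyl]phenyl}-N,N-dimethylmethanaminium iodide
Conditions: 20 (0.95 equiv), MeCN, 0 °C to rt, no base
Reagents that add atoms: none
Why: Mannich aminomethylation with a preformed iminium salt occurs ortho to a free phenol, so only the phloroglucinol ring reacts, and its two open positions are equivalent; the hydroiodide that forms is less nucleophilic toward a second iminium ion and cannot yet lose its amine.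

Step 12
Reactants: 21 {2,4-dihydroxy-6-methoxy-3-[2-methoxy-6-methyl-4-(triisopropylsilyloxy)benzoyl]phenyl}-N,N-dimethylmethanaminium iodide; 19 (2,6-dihydroxy-4-methoxyphenyl)[2-hydroxy-6-methyl-4-(triisopropylsilyloxy)phenyl]methanone
Product: 24 {3-[[2,4-dihydroxy-6-methoxy-3-[2-methoxy-6-methyl-4-(triisopropylsilyloxy)benzoyl]phenyl]methyl]-2,6-dihydroxy-4-methoxyphenyl}[2-hydroxy-6-methyl-4-(triisopropylsilyloxy)phenyl]methanone, via free Mannich base 22 (not isolated), via ortho-quinone methide 23 (not isolated)
Conditions: Et3N (1 equiv), 19 (2 equiv), 1,4-dioxane, 70 °C, slow addition of 21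
Reagents that add atoms: none
Why: Once triethylamine frees the Mannich base 22, its acidic chelated phenol protonates the nitrogen and the phenoxide expels dimethylamine to give the ortho-quinone methide 23, which is captured in a conjugate (Friedel–Crafts type) addition by the phloroglucinol ring of 19; the two open positions of that ring are equivalent and the silylated orcinol rings stay out.

Step 13
Reactants: 24 {3-[[2,4-dihydroxy-6-methoxy-3-[2-methoxy-6-methyl-4-(triisopropylsilyloxy)benzoyl]phenyl]methyl]-2,6-dihydroxy-4-methoxyphenyl}[2-hydroxy-6-methyl-4-(triisopropylsilyloxy)phenyl]methanone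
Product: 25 {3-[[2,4-dihydroxy-3-(4-hydroxy-2-methoxy-6-methylbenzoyl)-6-methoxyphenyl]methyl]-2,6-dihydroxy-4-methoxyphenyl}(2,4-dihydroxy-6-methylphenyl)methanone
Conditions: Bu4NF, AcOH, THF, 0 °C
Reagents that add atoms: none
Why: Fluoride cleavage of the two aryl silyl ethers; the acetic acid buffer keeps the medium from becoming basic enough to exchange the bridge or close a xanthone.

## Compound list

1 | 1-(2,6-dihydroxy-4-methoxyphenyl)ethan-1-one | CC(=O)c1c(O)cc(OC)cc1O | starting material
2 | 1-[2,6-bis(benzyloxy)-4-methoxyphenyl]ethan-1-one | CC(=O)c1c(OCc2ccccc2)cc(OC)cc1OCc1ccccc1 | intermediate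
3 | ethyl acetate | CCOC(C)=O | starting material
4 | 1-[2,6-bis(benzyloxy)-4-methoxyphenyl]butane-1,3-dione | CC(=O)CC(=O)c1c(OCc2ccccc2)cc(OC)cc1OCc1ccccc1 | intermediate
5 | malonyl dichloride (propanedioyl dichloride) | O=C(Cl)CC(=O)Cl | starting material
6 | 4-[2,6-bis(benzyloxy)-4-methoxybenzoyl]-3,5-dioxohexanoyl chloride (enolised, not isolated) | CC(=O)C(C(=O)CC(=O)Cl)C(=O)c1c(OCc2ccccc2)cc(OC)cc1OCc1ccccc1 | intermediate
7 | 5-[2,6-bis(benzyloxy)-4-methoxybenzoyl]-4-hydroxy-6-methyl-2H-pyran-2-one | CC1=C(C(=O)c2c(OCc3ccccc3)cc(OC)cc2OCc2ccccc2)C(O)=CC(=O)O1 | intermediate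
8 | 5-[2,6-bis(benzyloxy)-4-methoxybenzoyl]-4-methoxy-6-methyl-2H-pyran-2-one | COC1=CC(=O)OC(C)=C1C(=O)c1c(OCc2ccccc2)cc(OC)cc1OCc1ccccc1 | intermediate
9 | acetylene (ethyne) | C#C | starting material
10 | lithium acetylide (ethynyllithium, not isolated) | [Li]C#C | intermediate
11 | lithium ethynolate (not isolated) | [Li+].[O-]C#C | intermediate
12 | (triisopropylsilyloxy)ethyne | C#CO[Si](C(C)C)(C(C)C)C(C)C | intermediate
13 | 7-[2,6-bis(benzyloxy)-4-methoxybenzoyl]-8-methoxy-1-methyl-5-(triisopropylsilyloxy)-2-oxabicyclo[2.2.2]octa-5,7-dien-3-one (racemic, not isolated) | CC12OC(=O)C(C(OC)=C1C(=O)c1c(OCc3ccccc3)cc(OC)cc1OCc1ccccc1)C(O[Si](C(C)C)(C(C)C)C(C)C)=C2 | intermediate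
14 | [2,6-bis(benzyloxy)-4-methoxyphenyl][2-methoxy-6-methyl-4-(triisopropylsilyloxy)phenyl]methanone | COc1cc(O[Si](C(C)C)(C(C)C)C(C)C)cc(C)c1C(=O)c1c(OCc2ccccc2)cc(OC)cc1OCc1ccccc1 | intermediate
15 | (2,6-dihydroxy-4-methoxyphenyl)[2-methoxy-6-methyl-4-(triisopropylsilyloxy)phenyl]methanone | COc1cc(O[Si](C(C)C)(C(C)C)C(C)C)cc(C)c1C(=O)c1c(O)cc(OC)cc1O | intermediate
16 | 4-(benzyloxy)-5-[2,6-bis(benzyloxy)-4-methoxybenzoyl]-6-methyl-2H-pyran-2-one | CC1=C(C(=O)c2c(OCc3ccccc3)cc(OC)cc2OCc2ccccc2)C(OCc2ccccc2)=CC(=O)O1 | intermediate
17 | 8-(benzyloxy)-7-[2,6-bis(benzyloxy)-4-methoxybenzoyl]-1-methyl-5-(triisopropylsilyloxy)-2-oxabicyclo[2.2.2]octa-5,7-dien-3-one (racemic, not isolated) | CC12OC(=O)C(C(OCc3ccccc3)=C1C(=O)c1c(OCc3ccccc3)cc(OC)cc1OCc1ccccc1)C(O[Si](C(C)C)(C(C)C)C(C)C)=C2 | intermediate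
18 | [2-(benzyloxy)-6-methyl-4-(triisopropylsilyloxy)phenyl][2,6-bis(benzyloxy)-4-methoxyphenyl]methanone | Cc1cc(O[Si](C(C)C)(C(C)C)C(C)C)cc(OCc2ccccc2)c1C(=O)c1c(OCc2ccccc2)cc(OC)cc1OCc1ccccc1 | intermediate
19 | (2,6-dihydroxy-4-methoxyphenyl)[2-hydroxy-6-methyl-4-(triisopropylsilyloxy)phenyl]methanone | Cc1cc(O[Si](C(C)C)(C(C)C)C(C)C)cc(O)c1C(=O)c1c(O)cc(OC)cc1O | intermediate
20 | N,N-dimethylmethyleneiminium iodide | C=[N+](C)C.[I-] | starting material
21 | {2,4-dihydroxy-6-methoxy-3-[2-methoxy-6-methyl-4-(triisopropylsilyloxy)benzoyl]phenyl}-N,N-dimethylmethanaminium iodide | COc1cc(O[Si](C(C)C)(C(C)C)C(C)C)cc(C)c1C(=O)c1c(O)cc(OC)c(C[NH+](C)C)c1O.[I-] | intermediate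
22 | {3-[(dimethylamino)methyl]-2,6-dihydroxy-4-methoxyphenyl}[2-methoxy-6-methyl-4-(triisopropylsilyloxy)phenyl]methanone (not isolated) | COc1cc(O[Si](C(C)C)(C(C)C)C(C)C)cc(C)c1C(=O)c1c(O)cc(OC)c(CN(C)C)c1O | intermediate
23 | 3-hydroxy-5-methoxy-2-[2-methoxy-6-methyl-4-(triisopropylsilyloxy)benzoyl]-6-methylidenecyclohexa-2,4-dien-1-one (not isolated) | C=C1C(=O)C(C(=O)c2c(C)cc(O[Si](C(C)C)(C(C)C)C(C)C)cc2OC)=C(O)C=C1OC | intermediate
24 | {3-[[2,4-dihydroxy-6-methoxy-3-[2-methoxy-6-methyl-4-(triisopropylsilyloxy)benzoyl]phenyl]methyl]-2,6-dihydroxy-4-methoxyphenyl}[2-hydroxy-6-methyl-4-(triisopropylsilyloxy)phenyl]methanone | COc1cc(O)c(C(=O)c2c(C)cc(O[Si](C(C)C)(C(C)C)C(C)C)cc2O)c(O)c1Cc1c(OC)cc(O)c(C(=O)c2c(C)cc(O[Si](C(C)C)(C(C)C)C(C)C)cc2OC)c1O | intermediate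
25 | {3-[[2,4-dihydroxy-3-(4-hydroxy-2-methoxy-6-methylbenzoyl)-6-methoxyphenyl]methyl]-2,6-dihydroxy-4-methoxyphenyl}(2,4-dihydroxy-6-methylphenyl)methanone | COc1cc(O)c(C(=O)c2c(C)cc(O)cc2O)c(O)c1Cc1c(OC)cc(O)c(C(=O)c2c(C)cc(O)cc2OC)c1O | target

## Step count and least certain steps

Total: 13 steps. Longest linear sequence: 9 steps (steps 1, 2, 3, 4, 6, 7, 11, 12 and 13).

**Step 6 (key step) and step 9, the same reaction on 16.** The 4-alkoxy group is a donor on the diene, so the cycloaddition may be too slow at temperatures the siloxyalkyne tolerates, and the alkyne would then be consumed by rearrangement to a silylketene or by oligomerisation. A reversed orientation of the alkyne is the second risk. Fallback: replace the alkyne by a more nucleophilic alkene at the same two ring bonds. Setting out from 8, 1,1-bis(trimethylsilyloxy)ethene F1 (from trimethylsilyl acetate, LiN(iPr)2 and Me3SiCl) should add in the same orientation at lower temperature. Loss of CO2 and of trimethylsilanol, followed by aqueous work-up, should leave the free phenol [2,6-bis(benzyloxy)-4-methoxyphenyl](4-hydroxy-2-methoxy-6-methylphenyl)methanone F2. Silylation with i-Pr3SiCl and imidazole returns to the route at 14. From 16 the same two operations would pass through [2-(benzyloxy)-4-hydroxy-6-methylphenyl][2,6-bis(benzyloxy)-4-methoxyphenyl]methanone F3 and return at 18.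

**Step 3.** The bifunctional acid chloride may react a second time with the acidic hydroxypyrone (a further annulation), the HCl set free may cleave an ortho benzyl ether, and the lactone may close through the aroyl oxygen instead of the acetyl oxygen. Fallback: make the two bonds one at a time. Setting out from 4, C-acylation under soft enolisation (MgCl2, pyridine, CH2Cl2) with methyl 3-chloro-3-oxopropanoate should give methyl 4-acetyl-5-[2,6-bis(benzyloxy)-4-methoxyphenyl]-3,5-dioxopentanoate F4. This ester cannot react twice and forms without free HCl. Lactonisation with loss of methanol (DBU, toluene, heat) returns to the route at 7. The fallback removes the first two failure modes; which oxygen closes remains controlled by the substrate in both versions.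

**Step 5.** Monolithium acetylide may disproportionate to the insoluble dilithium salt before it is oxidised, and the parent ynolate may be silylated on carbon. Fallback: make the triple bond by elimination, as alkoxyacetylenes are made from 2-halovinyl ethers. This route does not start from 9. Bromoacetaldehyde F5, liberated from its commercial diethyl acetal, would be silylated on oxygen (i-Pr3SiOTf, i-Pr2NEt, CH2Cl2) to give [(Z)-2-bromoethenyl]oxytriisopropylsilane F6. Anti-elimination of HBr with LiN(iPr)2 in THF at −78 °C returns to the route at 12.

**Step 12.** The quinone methide may be captured by a second molecule of its own precursor (homo-coupling), the product may be alkylated again at its remaining open phloroglucinol positions, or the bridge may exchange under base. Fallback: change the electrophile from a quinone methide precursor to an aldehyde. Setting out from 15, Vilsmeier formylation (POCl3, DMF) should give 2,4-dihydroxy-6-methoxy-3-[2-methoxy-6-methyl-4-(triisopropylsilyloxy)benzoyl]benzaldehyde F7, which is stable and can be purified. Reductive arylation with 19 (Et3SiH, CF3CO2H, CH2Cl2, 0 °C), in which the carbinol formed from aldehyde and arene is ionised and reduced in the same flask under acidic, non-exchanging conditions, returns to the route at 24.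

## Further compounds

F1 | step 6 | 1,1-bis(trimethylsilyloxy)ethene | C=C(O[Si](C)(C)C)O[Si](C)(C)C
F2 | step 6 | [2,6-bis(benzyloxy)-4-methoxyphenyl](4-hydroxy-2-methoxy-6-methylphenyl)methanone | COc1cc(O)cc(C)c1C(=O)c1c(OCc2ccccc2)cc(OC)cc1OCc1ccccc1
F3 | step 9 | [2-(benzyloxy)-4-hydroxy-6-methylphenyl][2,6-bis(benzyloxy)-4-methoxyphenyl]methanone | Cc1cc(O)cc(OCc2ccccc2)c1C(=O)c1c(OCc2ccccc2)cc(OC)cc1OCc1ccccc1
F4 | step 3 | methyl 4-acetyl-5-[2,6-bis(benzyloxy)-4-methoxyphenyl]-3,5-dioxopentanoate | COC(=O)CC(=O)C(C(C)=O)C(=O)c1c(OCc2ccccc2)cc(OC)cc1OCc1ccccc1
F5 | step 5 | bromoacetaldehyde | BrCC=O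
F6 | step 5 | [(Z)-2-bromoethenyl]oxytriisopropylsilane | Br/C=C\O[Si](C(C)C)(C(C)C)C(C)C
F7 | step 12 | 2,4-dihydroxy-6-methoxy-3-[2-methoxy-6-methyl-4-(triisopropylsilyloxy)benzoyl]benzaldehyde | COc1cc(O[Si](C(C)C)(C(C)C)C(C)C)cc(C)c1C(=O)c1c(O)cc(OC)c(C=O)c1O
A1 | alternative 1 | [2,6-bis(benzyloxy)-4-methoxyphenyl](4-hydroxy-2-methoxy-6-methylphenyl)methanone | COc1cc(OCc2ccccc2)c(C(=O)c2c(C)cc(O)cc2OC)c(OCc2ccccc2)c1
A2 | alternative 1 | 1-[2,6-bis(benzyloxy)-4-methoxyphenyl]but-2-yn-1-one | CC#CC(=O)c1c(OCc2ccccc2)cc(OC)cc1OCc1ccccc1
A3 | alternative 1 | 1,1-dimethoxy-3-(trimethylsilyloxy)buta-1,3-diene | COC(OC)=CC(=C)O[Si](C)(C)C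
A4 | alternative 2 | {3-[[3-(4-benzyloxy-2-methoxy-6-methylbenzoyl)-2,4-dihydroxy-6-methoxyphenyl]methyl]-2,6-dihydroxy-4-methoxyphenyl}[2,4-bis(benzyloxy)-6-methylphenyl]methanone | COc1cc(O)c(C(=O)c2c(C)cc(OCc3ccccc3)cc2OCc2ccccc2)c(O)c1Cc1c(OC)cc(O)c(C(=O)c2c(C)cc(OCc3ccccc3)cc2OC)c1O
A5 | alternative 2 | 3-{[6-{2-[4-(benzyloxy)-2-methoxy-6-methylphenyl]-2-oxoethyl}-4-methoxy-2-oxo-2H-pyran-3-yl]methyl}-6-{2-[2,4-bis(benzyloxy)-6-methylphenyl]-2-oxoethyl}-4-methoxy-2H-pyran-2-one | COC1=C(CC2=C(OC)C=C(CC(=O)c3c(C)cc(OCc4ccccc4)cc3OC)OC2=O)C(=O)OC(CC(=O)c2c(C)cc(OCc3ccccc3)cc2OCc2ccccc2)=C1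
A6 | alternative 3 | [2,4-bis(benzyloxy)-6-methylphenyl]{2,6-bis(benzyloxy)-3-[[2-(benzyloxy)-6-hydroxy-4-(triisopropylsilyloxy)phenyl]methyl]-4-methoxyphenyl}methanone | COc1cc(OCc2ccccc2)c(C(=O)c2c(C)cc(OCc3ccccc3)cc2OCc2ccccc2)c(OCc2ccccc2)c1Cc1c(O)cc(O[Si](C(C)C)(C(C)C)C(C)C)cc1OCc1ccccc1
A7 | alternative 3 | 3-(benzyloxy)-4-({2,4-bis(benzyloxy)-3-[2,4-bis(benzyloxy)-6-methylbenzoyl]-6-methoxyphenyl}methyl)cyclobut-2-en-1-one (racemic) | O=C1C=C(OCc2ccccc2)C1Cc1c(OC)cc(OCc2ccccc2)c(C(=O)c2c(C)cc(OCc3ccccc3)cc2OCc2ccccc2)c1OCc1ccccc1
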